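## Structural features

The target is an isoflavone, a 4H-chromen-4-one in which the benzo ring A is fused through C4a–C8a to the γ-pyranone ring C (O1, C2, C3, C4). The 3,4-dimethoxyphenyl ring B hangs from C3 by a single C3–C1' bond. Ring A carries one substituent, an ether oxygen at C7 (para to C4a and so conjugated with the C4 carbonyl) that bears a 3-methylbut-2-enyl (prenyl) chain. There is no stereocentre and no stereogenic double bond, so no stereocentres stand next to each other and the problems are regiochemistry and chemoselectivity only. The fragile groups are the prenyl aryl ether, which ionises under acid and offers an electron-rich trisubstituted alkene to electrophilic oxidants, and C2 of the pyranone, a vinylogous ester carbon that hydroxide or alkoxide can attack with opening of ring C. The veratryl ring B is electron-rich enough to be attacked by strong electrophiles. The real difficulty is to put ring B on C3, beside the carbonyl carbon C4, and not on C2 beside O1, where aldol chemistry would naturally place it, and to do so before the prenyl ether is present. The key step uses the flavanone isomer, in which ring B sits on C2: the O1 lone pair can carry a positive charge at C2, so oxidation at C3 lets the 4'-methoxy-activated ring B move from C2 to C3, after which the C2=C3 bond forms.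

## Logic of the disconnections

11 ⇒ 10 + 9. The bond cut is the one between the C7 oxygen and the allylic CH2 of the side chain. The prenyl group is the only part of 11 that cannot meet an electrophilic iodine oxidant or a sulfonic acid, so it is set aside first. The gain is a skeleton with no alkene outside the rings. The forward step must alkylate oxygen and not C8, at the primary carbon of 9 and not with allylic transposition, under a base too mild to touch C2.

10 ⇒ 8. The bond cut is the O–acyl bond at C7. The C7 oxygen has to be masked during the oxidation, and the mask should also draw electron density out of ring A; an acetyl group does both and falls off under carbonate in an alcohol. The forward demand is cleavage without opening of ring C, which allows the unmasking and the alkylation of the previous paragraph to be run in one flask.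

8 ⇒ 6. The C3–C1' bond is cut, C1' is reattached to C2 and the C2=C3 bond is saturated, a 1,2-aryl shift read backwards with a change of oxidation level; the forward reaction passes through 7. The gain is decisive: the hard 3-aryl pattern becomes the 2-aryl pattern that condensation chemistry delivers. The forward step must oxidise C3 and then make ring B, and not the C2 hydrogen or the C4–C4a bond, the group that moves. The design of 6 serves this: the 4'-methoxy group makes ring B a strong migrating group, the C7 acetate keeps ring A electron-poor and hides the phenol, and the C2 oxygen stabilises the cation left behind. Other groups on the C7 oxygen were weighed and rejected: a free hydroxyl would be oxidised, a prenyl or allyl ether offers an alkene to the oxidant, and benzyl or acetal ethers leave ring A electron-rich (the acetal is also acid-labile). The improvement lies in the surroundings of the precursor: the oxidation is planned in an alcohol-free nitrile solvent, so the ketal pathway to ring contraction has no entry.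

6 ⇒ 5. The O–acetyl bond is cut. The acetate cannot be carried from the start because it would not survive the hydroxide of the condensation, so it is put on once ring C is closed and only one hydroxyl is left. The forward demand is acylation under conditions that do not reopen ring C.

5 ⇒ 4. The O1–C2 bond is cut (retro-oxa-Michael). Ring C and the only stereocentre disappear, leaving an open-chain enone. The forward ring closure is reversible, so it needs conditions that favour the closed form and recycling of unchanged 4.

4 ⇒ 1 + 2. The enone double bond is cut between the methyl carbon of 1 and the formyl carbon of 2; the forward reaction passes through 3. This is the aldol retron and leads to two commercial aromatic compounds. The forward demand is enolisation of a methyl ketone whose two phenols are ionised first, which calls for concentrated hydroxide and an aldehyde that cannot enolise.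

## Other disconnections considered

Alternative 1: The cut is the C3–C4 bond, made after the C2=C3 double bond is taken back to a tertiary alcohol at C3.
- Forward key step: the keto aldehyde 2-[2-(3,4-dimethoxyphenyl)-2-oxoethoxy]-4-(3-methylbut-2-enyloxy)benzaldehyde A1 would come from a resorcinol-derived salicylaldehyde by two O-alkylations, with 9 at the para oxygen and then with the α-bromo ketone of ring B at the ortho oxygen. A triazolium-derived N-heterocyclic carbene adds to the formyl group of A1; the amino enol so formed is an acyl anion equivalent at the future C4, and its 6-exo-trig attack on the aryl ketone carbon (future C3) would close ring C as rac-3-(3,4-dimethoxyphenyl)-3-hydroxy-7-(3-methylbut-2-enyloxy)chroman-4-one A2. Loss of water across C2–C3 of A2 would finish 11.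
- In its favour: ring B is tied to C3 by the connectivity of A1, so no migration has to win against another pathway. There is no oxidant, so the prenyl ether can be present from the first step and no protecting group is needed. The count is about four steps.
- Against it here: A1 is a salicylaldehyde phenacyl ether, the substrate of the Rap–Stoermer condensation. The base used to make it or to free the carbene can remove the acidic O–CH2–C(=O) hydrogens, add that carbon to the aldehyde and end in a 2-aroylbenzofuran. The aldehyde is deactivated by ortho and para oxygen donors and the ketone by the veratryl ring, so the umpolung addition should be slow exactly where the aldol is easy. The last step must dehydrate the tertiary alcohol of A2, which lies α to a carbonyl group, in the presence of the acid-sensitive prenyl ether, after a stereocentre has been built only to be destroyed.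
- Comparison: on structure this alternative is the better one, because the C3 attachment is unambiguous and the side chain needs no late introduction. On step economy it is the better one by one step on paper. On mechanism the chosen plan is stronger: 6 comes from aldol and oxa-Michael chemistry with no rival cyclisation mode, and the aryl shift is steered by two substituents already in place, whereas A1 carries a base-mediated side reaction into both its preparation and its key step.

Alternative 2: Three bonds of ring C are cut at once, O1–C8a, C4–C4a and O1–C2, which divides the skeleton into a ring A aryne and a three-carbon acid that carries ring B.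
- Forward key step: 2-(3,4-dimethoxyphenyl)-3-methoxyprop-2-enoic acid A3, as its carboxylate, would add through oxygen to the aryne set free by fluoride from 5-(benzyloxy)-3-chloro-2-(trimethylsilyl)phenyl trifluoromethanesulfonate A4. Addition occurs at the aryne carbon remote from chlorine (future C8a); the aryl anion beside chlorine (future C4a) attacks the ester carbonyl; the acyl group moves from oxygen to carbon; and the freed phenoxide replaces methoxide at the enol ether carbon (future C2) by addition–elimination. The product would be 7-benzyloxy-5-chloro-3',4'-dimethoxyisoflavone A5. Hydrogenolysis of the C–Cl and O–benzyl bonds of A5 would lead to 10, and alkylation with 9 to 11.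
- In its favour: ring C and three bonds are made in one operation from two fragments of similar size. Ring B is fixed at C3 by the acid A3. No oxidant is involved.
- Against it here: the chlorine is present only to direct the aryne addition, since a 4-alkoxy aryne alone would be expected to give 6- and 7-oxygenated isomers, and it must be removed again. The reductive removal of chlorine and benzyl from A5 has to spare the C2=C3 bond. A prenyl ether cannot ride through the aryne step (ene reaction with the aryne) or the hydrogenolysis, so protection and late alkylation are needed just as in the chosen plan. Simple O-arylation of the carboxylate by protonation of the aryl anion competes with acyl transfer. A4 and A3 each need several steps.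
- Comparison: on structure the alternative equals the chosen plan in needing a C7 mask and is worse in adding an atom that the target lacks. On mechanism it is the better one in convergence and in having no flavone-forming side path, but it trades this for a regiochemistry and a chemoselective reduction that the chosen plan never meets. On step economy it is clearly longer (about eight to nine steps against five).

Alternative 3: The cut is the C2=C3 double bond itself.
- Forward key step: the diene 1-[4-(tert-butyldimethylsilyloxy)-2-(ethenyloxy)phenyl]-2-(3,4-dimethoxyphenyl)prop-2-en-1-one A6 would undergo ring-closing metathesis between its aryl vinyl ether and the 1,1-disubstituted alkene of the 2-aryl enone under a second-generation Grubbs catalyst. Ethylene leaves and ring C closes as 7-(tert-butyldimethylsilyloxy)-3',4'-dimethoxyisoflavone A7. Removal of silicon from A7 with fluoride would give 10, and alkylation with 9 would give 11.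
- In its favour: the conditions are neutral and catalytic, no oxidant touches ring B, and the position of ring B is fixed before the ring is closed.
- Against it here: a vinyl ether gives a heteroatom-stabilised ruthenium carbene that turns over slowly. The partner alkene is hindered, electron-poor and 1,1-disubstituted, and the alkene formed in A7 is trisubstituted, so high catalyst loading and heat should be expected. The α-aryl enone of A6 is a Michael acceptor prone to polymerisation. A6 must be made from a deoxybenzoin by silylation, O-vinylation and α-methylenation, although a deoxybenzoin can be closed to an isoflavone directly with a one-carbon electrophile, which makes the metathesis a detour. A prenyl ether would offer the catalyst a third alkene, hence the silyl group.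
- Comparison: on structure the alternative is equal to the chosen plan (both need a C7 mask and late prenylation). On mechanism it is the better one in chemoselectivity towards electron-rich arenes and in having no isomeric by-pathway, but its ring closure pairs two of the least reactive metathesis partners. On step economy it is longer (about seven to eight steps).

Key step: step 4

Remark: the C2 stereocentre of 5, 6 and 7 is erased in step 4, so these compounds are made and used as racemates.

## Route

Step 1
Reactants: 1 2,4-dihydroxyacetophenone; 2 3,4-dimethoxybenzaldehyde
Product: 4 (E)-1-(2,4-dihydroxyphenyl)-3-(3,4-dimethoxyphenyl)prop-2-en-1-one, via aldol adduct 3 (not isolated)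
Conditions: KOH (50% aq.), EtOH, rt, 48 h; then aq. HCl, 0 °C
Reagents that add atoms: none
Why: Claisen–Schmidt (crossed aldol) condensation: 2 cannot enolise and is the only electrophile, the enolate of 1 adds to it to give 3, and E1cB loss of hydroxide gives the conjugated, thermodynamically preferred E-enone; concentrated KOH is needed because both phenols are ionised before the methyl group is deprotonated.

Step 2
Reactants: 4 (E)-1-(2,4-dihydroxyphenyl)-3-(3,4-dimethoxyphenyl)prop-2-en-1-one
Product: 5 rac-7-hydroxy-2-(3,4-dimethoxyphenyl)chroman-4-one
Conditions: NaOAc, EtOH–H2O, reflux, 24 h
Reagents that add atoms: none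
Why: Intramolecular oxa-Michael addition (6-endo-trig) of the 2'-phenoxide to the enone, the usual chalcone–flavanone isomerisation; the C2 stereocentre forms without control and 5 is racemic, which is harmless because C2 becomes trigonal again in step 4. The reaction is an equilibrium, so unchanged 4 should be recovered and resubmitted.

Step 3
Reactants: 5 rac-7-hydroxy-2-(3,4-dimethoxyphenyl)chroman-4-one
Product: 6 rac-2-(3,4-dimethoxyphenyl)-4-oxochroman-7-yl acetate (7-acetoxy-3',4'-dimethoxyflavanone)
Conditions: Ac2O, pyridine, CH2Cl2, 0 °C to rt
Reagents that add atoms: acetic anhydride, CC(=O)OC(C)=O
Why: O-Acetylation of the only free hydroxyl (phenol acylation); a weak amine base and low temperature are chosen so that ring C is not reopened by retro-oxa-Michael reaction before the phenol is capped.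

Step 4
Reactants: 6 rac-2-(3,4-dimethoxyphenyl)-4-oxochroman-7-yl acetate
Product: 8 3-(3,4-dimethoxyphenyl)-4-oxo-4H-chromen-7-yl acetate (7-acetoxy-3',4'-dimethoxyisoflavone), via C3 phenyl(tosyloxy)iodane 7 (not isolated)
Conditions: PhI(OH)OTs (1.2 equiv), MeCN, reflux
Reagents that add atoms: none
Why: The ketone enolises towards C3, its only α-carbon bearing hydrogen, and the enol attacks the trivalent iodine centre of the reagent with loss of water to give the C3 iodane 7. In the trans isomer of 7 ring B and the C3–I bond can both be axial and anti-periplanar, so ring B bridges C2 and C3 as a phenonium-type ion while iodobenzene departs, the iodine going from trivalent to monovalent. The bridge opens at C2, which puts ring B on C3 and leaves a C2 cation stabilised by the O1 lone pair, and loss of the C3 proton gives the C2=C3 bond of 8 in conjugation with the carbonyl group and ring B. The closest known reaction type is the oxidative 2,3-aryl migration of flavanones to isoflavones with trivalent iodine or trivalent thallium reagents, the laboratory counterpart of the aryl shift of isoflavone biosynthesis. No ring is closed (ring C is kept and only the C3–C1' bond is new) and no stereocentre is made; the C2 stereocentre of 6 is erased. The step needs aryl migration to win over loss of the C2 hydrogen (dehydrogenation), over migration of the C4–C4a bond (ring contraction) and over attack of the oxidant on the arenes. The 4'-methoxy group para to the migrating carbon secures the first, the alcohol-free nitrile solvent closes the ketal route to the second, and the C7 acetate, which lowers the electron density of ring A and hides the phenol, guards against the third.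

Step 5
Reactants: 8 3-(3,4-dimethoxyphenyl)-4-oxo-4H-chromen-7-yl acetate; 9 prenyl bromide (1-bromo-3-methylbut-2-ene)
Product: 11 3-(3,4-dimethoxyphenyl)-7-(3-methylbut-2-enyloxy)-4H-chromen-4-one (7-prenyloxy-3',4'-dimethoxyisoflavone), via 7-hydroxy-3',4'-dimethoxyisoflavone 10 (not isolated)
Conditions: K2CO3 (3 equiv), MeOH–THF, rt; evaporate; then 9 (1.3 equiv), DMF, rt
Reagents that add atoms: none
Why: Carbonate-mediated methanolysis of the aryl acetate gives the potassium phenoxide of 10, and Williamson ether synthesis (SN2 at the unhindered primary carbon of 9) then forms the aryl prenyl ether. The phenoxide is conjugated with the C4 carbonyl, which favours O- over C-alkylation in DMF and deactivates C2 towards nucleophiles; removing methanol before 9 is added prevents its solvolysis.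

## Compound list

1 | 1-(2,4-dihydroxyphenyl)ethan-1-one (2,4-dihydroxyacetophenone) | CC(=O)c1ccc(O)cc1O | starting material
2 | 3,4-dimethoxybenzaldehyde | COc1ccc(C=O)cc1OC | starting material
3 | rac-1-(2,4-dihydroxyphenyl)-3-(3,4-dimethoxyphenyl)-3-hydroxypropan-1-one (aldol adduct) | COc1ccc(C(O)CC(=O)c2ccc(O)cc2O)cc1OC | intermediate (not isolated)
4 | (E)-1-(2,4-dihydroxyphenyl)-3-(3,4-dimethoxyphenyl)prop-2-en-1-one | COc1ccc(/C=C/C(=O)c2ccc(O)cc2O)cc1OC | intermediate
5 | rac-7-hydroxy-2-(3,4-dimethoxyphenyl)chroman-4-one | COc1ccc(C2CC(=O)c3ccc(O)cc3O2)cc1OC | intermediate
6 | rac-2-(3,4-dimethoxyphenyl)-4-oxochroman-7-yl acetate | CC(=O)Oc1ccc2c(c1)OC(c1ccc(OC)c(OC)c1)CC2=O | intermediate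
7 | rac-(2,3-trans)-2-(3,4-dimethoxyphenyl)-4-oxo-3-[phenyl(tosyloxy)-λ3-iodanyl]chroman-7-yl acetate (one enantiomer drawn) | CC(=O)Oc1ccc2c(c1)O[C@@H](c1ccc(OC)c(OC)c1)[C@H](I(OS(=O)(=O)c1ccc(C)cc1)c1ccccc1)C2=O | intermediate (not isolated)
8 | 3-(3,4-dimethoxyphenyl)-4-oxo-4H-chromen-7-yl acetate | CC(=O)Oc1ccc2c(c1)occ(-c1ccc(OC)c(OC)c1)c2=O | intermediate
9 | 1-bromo-3-methylbut-2-ene (prenyl bromide) | CC(C)=CCBr | starting material
10 | 7-hydroxy-3-(3,4-dimethoxyphenyl)-4H-chromen-4-one (present as its potassium salt) | COc1ccc(-c2coc3cc(O)ccc3c2=O)cc1OC | intermediate (not isolated)
11 | 3-(3,4-dimethoxyphenyl)-7-(3-methylbut-2-enyloxy)-4H-chromen-4-one | COc1ccc(-c2coc3cc(OCC=C(C)C)ccc3c2=O)cc1OC | target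

## Step count and risk

Total step count: 5. Longest linear sequence: 5 steps (1 to 11); 2 and 9 enter as commercial partners.

Step 4 (key step). The most likely failure is loss of the C2 hydrogen in place of aryl migration, because the cis isomer of 7 places that hydrogen, and not ring B, anti to the C–I bond. Electrophilic attack of the oxidant on the electron-rich ring B and acid-promoted loss of the acetate followed by oxidation of the phenol are further risks. The fallback gives up the aryl shift and forms the C3–C1' bond by cross-coupling. It sets out from 1: selective alkylation of the non-chelated 4-hydroxyl (MeOCH2Cl, iPr2NEt, CH2Cl2) would give 1-[2-hydroxy-4-(methoxymethoxy)phenyl]ethan-1-one F1. Condensation with Me2NCH(OMe)2 at 90 °C would give (E)-3-(dimethylamino)-1-[2-hydroxy-4-(methoxymethoxy)phenyl]prop-2-en-1-one F2. Iodine with pyridine in CHCl3 would close ring C and iodinate C3 to 3-iodo-7-(methoxymethoxy)-4H-chromen-4-one F3. Suzuki–Miyaura coupling with (3,4-dimethoxyphenyl)boronic acid, using Pd(PPh3)4 (a zerovalent palladium complex) and Na2CO3 in DME–H2O at 80 °C, would give 3-(3,4-dimethoxyphenyl)-7-(methoxymethoxy)-4H-chromen-4-one F4. HCl in MeOH would remove the acetal, and the route is rejoined at 10, which is alkylated with 9 as in the second stage of step 5.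

Step 2. The most likely failure is incomplete ring closure, because the reaction is an equilibrium in which the ionised 4'-hydroxyl and the electron-rich ring B both stabilise the open enone, and reopening on long heating drains the product. The fallback leaves out the flavanone and carries out the aryl shift on the open chain. It sets out from 4: acetylation of both hydroxyls (Ac2O, pyridine) would give 4-[(E)-3-(3,4-dimethoxyphenyl)prop-2-enoyl]-1,3-phenylene diacetate F5. Oxidative 1,2-aryl migration with PhI(OH)OTs in MeOH–HC(OMe)3 at rt would give rac-4-[2-(3,4-dimethoxyphenyl)-3,3-dimethoxypropanoyl]-1,3-phenylene diacetate F6. HCl in MeOH at reflux would cleave both acetates and close ring C with loss of methanol. The route is rejoined at 10 and finished by alkylation with 9.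

Step 1. The most likely failure is slow enolisation, because both phenols are ionised first and the dianion resists a third deprotonation at the methyl group; the long exposure of 2 to concentrated KOH then invites its Cannizzaro disproportionation. The fallback changes the protecting-group strategy so that only one phenoxide is present. It sets out from 1: 3,4-dihydro-2H-pyran with pyridinium tosylate in CH2Cl2 would give rac-1-[2-hydroxy-4-(tetrahydro-2H-pyran-2-yloxy)phenyl]ethan-1-one F7. Condensation with 2 under Ba(OH)2·8H2O in MeOH would give rac-(E)-3-(3,4-dimethoxyphenyl)-1-[2-hydroxy-4-(tetrahydro-2H-pyran-2-yloxy)phenyl]prop-2-en-1-one F8. TsOH·H2O in MeOH at rt would remove the acetal, and the route is rejoined at 4.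

Step 5. The most likely failures are consumption of 9 by residual methanol and methoxide, and addition of methoxide to C2 with opening of ring C while the acetate is being cleaved; alkylation at C8 or with allylic transposition is a lesser risk. The fallback avoids base and the allylic bromide. It sets out from 8: acid-catalysed methanolysis (cat. HCl, MeOH, rt to 40 °C) would give 10, which is isolated and etherified with 3-methylbut-2-en-1-ol under Mitsunobu conditions (PPh3, diisopropyl azodicarboxylate, THF, 0 °C to rt). The route is rejoined at 11; no new compound is made.

## Further compounds

F1 | step 4 | 1-[2-hydroxy-4-(methoxymethoxy)phenyl]ethan-1-one | CC(=O)c1ccc(OCOC)cc1O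
F2 | step 4 | (E)-3-(dimethylamino)-1-[2-hydroxy-4-(methoxymethoxy)phenyl]prop-2-en-1-one | CN(C)/C=C/C(=O)c1ccc(OCOC)cc1O
F3 | step 4 | 3-iodo-7-(methoxymethoxy)-4H-chromen-4-one | COCOc1ccc2c(c1)occ(I)c2=O
F4 | step 4 | 3-(3,4-dimethoxyphenyl)-7-(methoxymethoxy)-4H-chromen-4-one | COCOc1ccc2c(c1)occ(-c1ccc(OC)c(OC)c1)c2=O
F5 | step 2 | 4-[(E)-3-(3,4-dimethoxyphenyl)prop-2-enoyl]-1,3-phenylene diacetate | COc1ccc(/C=C/C(=O)c2ccc(OC(C)=O)cc2OC(C)=O)cc1OC
F6 | step 2 | rac-4-[2-(3,4-dimethoxyphenyl)-3,3-dimethoxypropanoyl]-1,3-phenylene diacetate | COc1ccc(C(C(OC)OC)C(=O)c2ccc(OC(C)=O)cc2OC(C)=O)cc1OC
F7 | step 1 | rac-1-[2-hydroxy-4-(tetrahydro-2H-pyran-2-yloxy)phenyl]ethan-1-one | CC(=O)c1ccc(OC2CCCCO2)cc1O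
F8 | step 1 | rac-(E)-3-(3,4-dimethoxyphenyl)-1-[2-hydroxy-4-(tetrahydro-2H-pyran-2-yloxy)phenyl]prop-2-en-1-one | COc1ccc(/C=C/C(=O)c2ccc(OC3CCCCO3)cc2O)cc1OC
F0 | step 5 | none | none
A1 | alternative 1 | 2-[2-(3,4-dimethoxyphenyl)-2-oxoethoxy]-4-(3-methylbut-2-enyloxy)benzaldehyde | COc1ccc(C(=O)COc2cc(OCC=C(C)C)ccc2C=O)cc1OC
A2 | alternative 1 | rac-3-(3,4-dimethoxyphenyl)-3-hydroxy-7-(3-methylbut-2-enyloxy)chroman-4-one | COc1ccc(C2(O)COc3cc(OCC=C(C)C)ccc3C2=O)cc1OC
A3 | alternative 2 | 2-(3,4-dimethoxyphenyl)-3-methoxyprop-2-enoic acid (alkene geometry not defined, either isomer serves) | COC=C(C(=O)O)c1ccc(OC)c(OC)c1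
A4 | alternative 2 | 5-(benzyloxy)-3-chloro-2-(trimethylsilyl)phenyl trifluoromethanesulfonate | C[Si](C)(C)c1c(Cl)cc(OCc2ccccc2)cc1OS(=O)(=O)C(F)(F)F
A5 | alternative 2 | 7-benzyloxy-5-chloro-3',4'-dimethoxyisoflavone | COc1ccc(-c2coc3cc(OCc4ccccc4)cc(Cl)c3c2=O)cc1OC
A6 | alternative 3 | 1-[4-(tert-butyldimethylsilyloxy)-2-(ethenyloxy)phenyl]-2-(3,4-dimethoxyphenyl)prop-2-en-1-one | C=COc1cc(O[Si](C)(C)C(C)(C)C)ccc1C(=O)C(=C)c1ccc(OC)c(OC)c1
A7 | alternative 3 | 7-(tert-butyldimethylsilyloxy)-3',4'-dimethoxyisoflavone | COc1ccc(-c2coc3cc(O[Si](C)(C)C(C)(C)C)ccc3c2=O)cc1OC
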